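## The problem

The target is a 2,3-dihydro-1-benzofuran: a benzene ring (C3a to C7a) fused to the oxygen ring O1–C2–C3. C2 (S) carries a 1-formylvinyl group, C3 (R) carries an acetoxy group trans to it, and C5 carries an (R)-1-(angeloyloxy)ethyl group.

C2 and C3 are neighbours, so one can control the other; their trans arrangement corresponds to an anti 1,2-dioxygenated pair in an open-chain precursor. The side-chain carbinol lies para to O1, too far away to be influenced by them, and needs reagent control.

Several groups will not survive rough treatment: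
- The benzylic C3–O bond next to C2–H can ionise in acid or eliminate with base, and either path ends in the aromatic benzofuran.
- The side-chain ester is a p-alkoxybenzylic ester once the C5 carbonyl is reduced, so it ionises and racemises in acid.
- The angelate isomerises easily to the tiglate.
- The 2-substituted acrolein has an aryloxy leaving group on its allylic carbon, so nucleophiles can open the ring by addition–elimination. The aldehyde therefore has to appear last, under neutral conditions.

The feature that makes the key step possible is the substitution of the benzene ring. It carries only O1 at C7a, C3 at C3a and one carbon substituent at C5, with C4, C6 and C7 as CH. It is thus the sum of three alkynes: an ynol ether O1–C7a≡C7, an alkyne C3a≡C4 held at 1,6-distance by the O1–C2–C3 tether, and a terminal alkyne supplying C5 and C6.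

Two consequences follow. C7 must end as CH, so any group placed there to steer regiochemistry has to be traceless. And O1 sits on C2, which is allylic in the target. An ynol ether there would be an allyl alkynyl ether, a class that undergoes Claisen-type [3,3] rearrangement to a ketene far below room temperature. The alkene therefore has to stay masked until the arene exists.

## Retrosynthesis

**Aldehyde last.** Target 24 is cut at the formyl C=O back to primary allylic alcohol 23, and 23 to its silyl ether 22. A neutral oxidation of an allylic alcohol is preferred over selenium dioxide oxidation of an isopropenyl group on the finished molecule, which would have to distinguish four allylic positions. It asks only that the oxygen already be in place.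

**Esters and side-chain stereocentre.** 22 is cut at the angelate C–O bond to (R)-carbinol 19 and angelic acid 20. 19 comes from aryl methyl ketone 18 by catalyst-controlled reduction. 18 comes from hydroxy ketone 17 by acetylation, and 17 from diol 16 by silylation of the primary hydroxyl. The ketone is kept as long as possible because it deactivates the ring and protects both benzylic C–O bonds from acid.

**Unmasking.** 16 is traced to 15, which still carries the C7 silyl group, the MOM ether and the dioxolane. All three leave in one acidic operation. 15 comes from oxirane 14 by base-mediated isomerisation to the allylic alcohol. This is done before the acid step because an oxirane would not survive it, and it needs the ketone masked, which the dioxolane provides.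

**Key cut.** 14 is cut at C3a–C7a, C4–C5 and C6–C7 into diyne 11 and alkyne 13. This removes both rings and leaves an acyclic chain with two stereocentres. The forward (2+2+2) cycloaddition must pair the two tethered alkynes and insert 13 with its substituted carbon at C4. The triethylsilyl group on the ynol ether terminus blocks the other side. 13 is the dioxolane of but-3-yn-2-one 12; the free ynone would trimerise easily and would not survive the later amide base.

**Ynol ether.** 11 comes from 10 by removal of the carbon-bound trimethylsilyl group. 10 comes from dichlorovinyl ether 8 through lithium alkynolate ether 9, and 8 from alcohol 6 and trichloroethylene 7. The O1–C7a bond is thus made on a simple secondary alkoxide. The sequence only works because C2 carries an oxirane and not an alkene.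

**Resolution and masking in one.** 6 is cut at the oxirane back to racemic allylic alcohol 5. Titanium–tartrate epoxidation under kinetic-resolution conditions selects the (3S,4R) half, removes the alkene that would trigger the [3,3] shift, and installs the oxygen that becomes the aldehyde. A separate resolution, a separate mask and a late allylic oxidation would each cost a step.

**C2–C3 bond.** 5 is cut between the two oxygenated carbons into methacrolein 3 and allenylzinc 4, made from MOM ether 2 of 3-(trimethylsilyl)prop-2-yn-1-ol 1. The addition is known to give the anti pair, which becomes the trans ring relationship.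

## Roads not taken

Alternative 1: The cut is at C3–C3a and O1–C2. A bromomagnesium para-halophenoxide adds through its ortho carbon to an epoxy aldehyde. After cation exchange the phenoxide oxygen opens the oxirane at the adjacent carbon, giving A1, (2R,3R)-5-bromo-2-(2-hydroxypropan-2-yl)-2,3-dihydro-1-benzofuran-3-ol.
- Merits: the arene is bought, both ring bonds form in one flask, and the C2 configuration comes from a reliable asymmetric epoxidation of an allylic alcohol. The route to A1 is much shorter than the route to 14.
- Weak points: the facial selectivity of the aldehyde addition that sets C3 is not assured. A1 then needs a bromide-to-acetyl exchange. It also needs a regioselective dehydration of a tertiary alcohol beside the ring oxygen, where ring expansion to a chroman and aromatisation compete. Finally it needs an allylic oxidation of the isopropenyl group.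
- Comparison: in step count and in use of known reactions this road is better up to the bicyclic core. The chosen plan sets against it that the future aldehyde oxygen is in place from step 3 and that no dehydration or late selenium dioxide oxidation is required.

Alternative 2: The cut is at C2–C3 and O1–C2. The ylide from a chiral 2-substituted allyl sulfonium salt adds to the aldehyde of a 5-acylsalicylaldehyde, and the ortho phenoxide displaces the sulfide at the same carbon. The product is A2, 1-[(2S,3R)-2-(3-{[tert-butyl(dimethyl)silyl]oxy}prop-1-en-2-yl)-3-hydroxy-2,3-dihydro-1-benzofuran-5-yl]ethan-1-one.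
- Merits: A2 is the same compound as 17 of the chosen route, and would be reached in a handful of steps instead of eleven, with the protected hydroxymethyl group already present.
- Weak points: one step must deliver both the trans relationship and the absolute configuration. Allyl sulfonium ylides are prone to [2,3]-sigmatropic rearrangement and reversible betaine formation. The aldehyde is deactivated by the adjacent phenoxide, and the chiral sulfide is used stoichiometrically.
- Comparison: if its selectivities hold, this road is clearly superior in step economy. The chosen plan sets against it that relative and absolute configuration come from two well-understood reactions (anti-selective allenylzinc addition, tartrate-controlled epoxidation). Because the two roads meet at 17, a variant of this one is kept as the rescue for the key step.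

Alternative 3: The five-membered ring is traced back to a six-membered chroman. Triflation of the C3 hydroxyl of a trans 4-acetoxy-3-hydroxy-2,2-dimethylchroman should let the ring oxygen attack C3 with inversion and release the gem-dimethyl carbon as the isopropenyl group. The product is A3, (2S,3R)-5-acetyl-2-(prop-1-en-2-yl)-2,3-dihydro-1-benzofuran-3-yl acetate.
- Merits: the chroman stereocentres come from a catalytic asymmetric epoxidation of a chromene. A3 already has the acetyl group, the acetate and the isopropenyl group, and is only three operations from the target. This is the shortest road.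
- Weak points: the ring oxygen is para to an acetyl group and a poor neighbouring group. The vicinal acetate is a better one and would lead to retention or acyl migration, and simple elimination to the chromene also competes. The last step would again be an allylic oxidation on the complete molecule, with the angelate and two benzylic esters present.
- Comparison: shorter, but it rests on a participation that the substitution pattern disfavours. The chosen plan is longer, but after its key step every operation is of a standard kind and no late allylic C–H oxidation is needed.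

Key step: step 8

Assumption: compounds 4 and 5 are racemic and drawn as one enantiomer. The oxirane centre in 6 to 14 is assigned from the usual erythro selectivity of the titanium–tartrate epoxidation and is erased in step 9.

## Route

Step 1
Reactants: 1 3-(trimethylsilyl)prop-2-yn-1-ol
Product: 2 trimethyl[3-(methoxymethoxy)prop-1-yn-1-yl]silane
Conditions: MOMCl, iPr2NEt, CH2Cl2, 0 °C → rt
Reagents that add atoms: chloromethyl methyl ether, `COCCl`
Why: O-Alkylation of a primary alcohol (MOM protection); the acetal oxygen later assists the α-lithiation and stabilises the allenylmetal.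

Step 2
Reactants: 2 trimethyl[3-(methoxymethoxy)prop-1-yn-1-yl]silane; 3 methacrolein
Product: 5 rac-(3S,4R)-4-(methoxymethoxy)-2-methyl-6-(trimethylsilyl)hex-1-en-5-yn-3-ol, via allenylzinc bromide 4 (not isolated)
Conditions: s-BuLi, Et2O, −78 °C; ZnBr2; then 3, −78 → −20 °C
Reagents that add atoms: none
Why: Propargylic α-lithiation and transmetalation give the γ-alkoxy allenylzinc, which adds to the aldehyde in an SE2′ sense through a closed six-membered transition state (allenylzinc propargylation); this sets C3 and C4 anti, only 1,2-addition to the enal is expected, and the product is racemic.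

Step 3
Reactants: 5 rac-(3S,4R)-4-(methoxymethoxy)-2-methyl-6-(trimethylsilyl)hex-1-en-5-yn-3-ol
Product: 6 (1R,2R)-2-(methoxymethoxy)-1-[(2S)-2-methyloxiran-2-yl]-4-(trimethylsilyl)but-3-yn-1-ol
Conditions: Ti(OiPr)4 (15 mol%), D-(−)-diisopropyl tartrate (20 mol%), t-BuOOH (0.45 equiv), 4 Å MS, CH2Cl2, −20 °C
Reagents that add atoms: tert-butyl hydroperoxide, `CC(C)(C)OO`
Why: Sharpless asymmetric epoxidation run as a kinetic resolution: with the D-(−)-tartrate the (3S,4R) half of 5 reacts fast and is epoxidised anti to the carbinol substituent (erythro product, new oxirane centre S under tartrate and carbinol control), while the (3R,4S) half stays as allylic alcohol and is separated; stopping below half conversion keeps 6 enantiomerically pure. The oxirane also removes the alkene that would make the later ynol ether an allyl alkynyl ether.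

Step 4
Reactants: 6 (1R,2R)-2-(methoxymethoxy)-1-[(2S)-2-methyloxiran-2-yl]-4-(trimethylsilyl)but-3-yn-1-ol; 7 trichloroethylene
Product: 8 trimethyl[(3R,4R)-4-{[(E)-1,2-dichloroethenyl]oxy}-3-(methoxymethoxy)-4-[(2S)-2-methyloxiran-2-yl]but-1-yn-1-yl]silane
Conditions: KH, THF, 0 °C; then 7, −78 °C → rt
Reagents that add atoms: none
Why: Base-induced elimination of HCl from trichloroethylene gives dichloroacetylene, to which the potassium alkoxide adds anti (O-dichlorovinylation); the neighbouring oxirane carbon is quaternary, so Payne-type attack by the alkoxide should be slow at low temperature.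

Step 5
Reactants: 8 trimethyl[(3R,4R)-4-{[(E)-1,2-dichloroethenyl]oxy}-3-(methoxymethoxy)-4-[(2S)-2-methyloxiran-2-yl]but-1-yn-1-yl]silane
Product: 10 triethyl(2-{[(1R,2R)-2-(methoxymethoxy)-1-[(2S)-2-methyloxiran-2-yl]-4-(trimethylsilyl)but-3-yn-1-yl]oxy}ethynyl)silane, via lithium alkynolate ether 9 (not isolated)
Conditions: n-BuLi (2.3 equiv), Et2O, −78 → −40 °C; Et3SiCl, −78 → 0 °C
Reagents that add atoms: chlorotriethylsilane, `CC[Si](Cl)(CC)CC`
Why: Deprotonation, loss of LiCl and chlorine–lithium exchange convert the dichlorovinyl ether into the lithiated ynol ether, which is silylated on carbon (ynol ether synthesis by dehydrohalogenation); at −78 °C butyllithium is consumed by these fast steps before it can open a 2,2-disubstituted oxirane, and with the alkene masked no [3,3] shift is possible.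

Step 6
Reactants: 10 triethyl(2-{[(1R,2R)-2-(methoxymethoxy)-1-[(2S)-2-methyloxiran-2-yl]-4-(trimethylsilyl)but-3-yn-1-yl]oxy}ethynyl)silane
Product: 11 triethyl(2-{[(1R,2R)-2-(methoxymethoxy)-1-[(2S)-2-methyloxiran-2-yl]but-3-yn-1-yl]oxy}ethynyl)silane
Conditions: K2CO3 (0.2 equiv), MeOH, 0 °C
Reagents that add atoms: none
Why: Base-catalysed methanolysis of an alkynyl–SiMe3 bond; the bulkier triethylsilyl group on the ynol ether carbon should be cleaved more slowly, so the reaction is stopped at the mono-desilylated stage, and ynol ethers are stable to base.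

Step 7
Reactants: 12 but-3-yn-2-one
Product: 13 2-ethynyl-2-methyl-1,3-dioxolane
Conditions: (Me3SiOCH2)2, TMSOTf (2 mol%), CH2Cl2, −78 °C
Reagents that add atoms: 1,2-bis(trimethylsilyloxy)ethane, `C[Si](C)(C)OCCO[Si](C)(C)C`
Why: Noyori ketalisation with the bis-silyl ether of the diol masks the ketone at low temperature without conjugate addition to the ynone; the ketal turns the partner into a simple propargylic alkyne and shields the carbonyl from the amide base of step 9.

Step 8
Reactants: 11 triethyl(2-{[(1R,2R)-2-(methoxymethoxy)-1-[(2S)-2-methyloxiran-2-yl]but-3-yn-1-yl]oxy}ethynyl)silane; 13 2-ethynyl-2-methyl-1,3-dioxolane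
Product: 14 triethyl{(2R,3R)-3-(methoxymethoxy)-5-(2-methyl-1,3-dioxolan-2-yl)-2-[(2S)-2-methyloxiran-2-yl]-2,3-dihydro-1-benzofuran-7-yl}silane
Conditions: (C5Me5)RuCl(cod) (5–10 mol%), 13 (4 equiv), ClCH2CH2Cl, rt, slow addition of 11
Reagents that add atoms: none
Why: Proposed new method: (C5Me5)RuCl(cod) (divalent ruthenium) loses cyclooctadiene and binds both alkynes of 11; oxidative cyclisation gives a ruthenacyclopentadiene and with it the C3a–C7a bond, so the dihydrofuran ring is closed as the five-membered ring fused to the metallacycle, for which the three-atom O1–C2–C3 tether is the ideal length. Terminal alkyne 13 then inserts into the unhindered Ru–C4 bond, not the silyl-blocked Ru–C7 bond, with its substituted carbon bonding to C4, and reductive elimination closes the benzene ring (C4–C5 and C6–C7 bonds) and frees the catalyst. The closest known reactions are (C5Me5)RuCl(cod)- and RhCl(PPh3)3-catalysed (2+2+2) cycloadditions of 1,6-diynes, ynamide-tethered ones included, with terminal alkynes, where the alkyne substituent ends up meta to a substituent on a diyne terminus, and cobalt-mediated cocyclisations that accept a silylated alkoxyalkyne as one partner; an ynol ether as the tether itself is without precedent. No stereocentre is formed, and C2 and C3 lie on the tether and are not touched. The step needs regioselectivity (ketal-bearing carbon at C5, not C6), secured by the triethylsilyl group on the ynol ether terminus, and cross- over homo-coupling, secured by slow addition of 11 to an excess of 13. The oxirane, the MOM ether and the dioxolane are spectators, and since the C2 substituent is no longer an alkene the ynol ether cannot escape by a Claisen-type [3,3] shift.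

Step 9
Reactants: 14 triethyl{(2R,3R)-3-(methoxymethoxy)-5-(2-methyl-1,3-dioxolan-2-yl)-2-[(2S)-2-methyloxiran-2-yl]-2,3-dihydro-1-benzofuran-7-yl}silane
Product: 15 2-[(2S,3R)-3-(methoxymethoxy)-5-(2-methyl-1,3-dioxolan-2-yl)-7-(triethylsilyl)-2,3-dihydro-1-benzofuran-2-yl]prop-2-en-1-ol
Conditions: Et2AlCl, LiTMP, toluene, 0 °C → rt; aqueous potassium sodium tartrate work-up
Reagents that add atoms: none
Why: Epoxide-to-allylic-alcohol isomerisation with diethylaluminium 2,2,6,6-tetramethylpiperidide (syn β-elimination through a cyclic transition state); the methyl group is the least hindered β-position, so the 2-substituted allyl alcohol should form; C2 and C3 are untouched and the oxirane stereocentre disappears.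

Step 10
Reactants: 15 2-[(2S,3R)-3-(methoxymethoxy)-5-(2-methyl-1,3-dioxolan-2-yl)-7-(triethylsilyl)-2,3-dihydro-1-benzofuran-2-yl]prop-2-en-1-ol
Product: 16 1-[(2S,3R)-3-hydroxy-2-(3-hydroxyprop-1-en-2-yl)-2,3-dihydro-1-benzofuran-5-yl]ethan-1-one
Conditions: CF3CO2H–H2O (9:1), CH2Cl2, 0 °C → rt; then NaHCO3, MeOH
Reagents that add atoms: water, `O`
Why: Ipso-protodesilylation at C7 (electrophilic aromatic substitution, helped by the ortho ring oxygen and the β-silicon effect) together with acetal hydrolysis of the dioxolane and the MOM ether; the ketone is released first and deactivates the ring against ionisation at C3, the alkene is shielded from protonation by two β-oxygens, and water suppresses formal formation from the MOM fragment.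

Step 11
Reactants: 16 1-[(2S,3R)-3-hydroxy-2-(3-hydroxyprop-1-en-2-yl)-2,3-dihydro-1-benzofuran-5-yl]ethan-1-one
Product: 17 1-[(2S,3R)-2-(3-{[tert-butyl(dimethyl)silyl]oxy}prop-1-en-2-yl)-3-hydroxy-2,3-dihydro-1-benzofuran-5-yl]ethan-1-one
Conditions: TBSCl (1.05 equiv), imidazole, CH2Cl2, −20 → 0 °C
Reagents that add atoms: tert-butyl(chloro)dimethylsilane, `CC(C)(C)[Si](C)(C)Cl`
Why: Selective silylation of the primary allylic hydroxyl over the hindered secondary benzylic one.

Step 12
Reactants: 17 1-[(2S,3R)-2-(3-{[tert-butyl(dimethyl)silyl]oxy}prop-1-en-2-yl)-3-hydroxy-2,3-dihydro-1-benzofuran-5-yl]ethan-1-one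
Product: 18 (2S,3R)-5-acetyl-2-(3-{[tert-butyl(dimethyl)silyl]oxy}prop-1-en-2-yl)-2,3-dihydro-1-benzofuran-3-yl acetate
Conditions: Ac2O, pyridine, DMAP (cat.), CH2Cl2, 0 °C
Reagents that add atoms: acetic anhydride, `CC(=O)OC(C)=O`
Why: DMAP-catalysed acetylation of the secondary alcohol; the mild base and low temperature should not cause β-elimination towards the benzofuran.

Step 13
Reactants: 18 (2S,3R)-5-acetyl-2-(3-{[tert-butyl(dimethyl)silyl]oxy}prop-1-en-2-yl)-2,3-dihydro-1-benzofuran-3-yl acetate
Product: 19 (2S,3R)-2-(3-{[tert-butyl(dimethyl)silyl]oxy}prop-1-en-2-yl)-5-[(1R)-1-hydroxyethyl]-2,3-dihydro-1-benzofuran-3-yl acetate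
Conditions: (S)-2-methyl-CBS-oxazaborolidine (20 mol%), catecholborane, toluene, −78 °C
Reagents that add atoms: none
Why: Corey–Bakshi–Shibata reduction of an aryl methyl ketone; the (S)-catalyst treats the aryl group as the large substituent and should give the (R)-carbinol under catalyst control, as with acetophenone, and catecholborane is used so the 1,1-disubstituted alkene is not hydroborated.

Step 14
Reactants: 19 (2S,3R)-2-(3-{[tert-butyl(dimethyl)silyl]oxy}prop-1-en-2-yl)-5-[(1R)-1-hydroxyethyl]-2,3-dihydro-1-benzofuran-3-yl acetate; 20 angelic acid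
Product: 22 (1R)-1-[(2S,3R)-3-(acetyloxy)-2-(3-{[tert-butyl(dimethyl)silyl]oxy}prop-1-en-2-yl)-2,3-dihydro-1-benzofuran-5-yl]ethyl (2Z)-2-methylbut-2-enoate, via mixed trichlorobenzoic anhydride 21 (not isolated)
Conditions: 20, 2,4,6-trichlorobenzoyl chloride, Et3N, toluene, rt; then 19, 70 °C
Reagents that add atoms: none
Why: Yamaguchi-type esterification through the mixed anhydride, run without a nucleophilic catalyst so the Z alkene of the angeloyl unit is not isomerised to the tigloyl isomer; the carbinol configuration is retained because the acyl C–O bond is formed.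

Step 15
Reactants: 22 (1R)-1-[(2S,3R)-3-(acetyloxy)-2-(3-{[tert-butyl(dimethyl)silyl]oxy}prop-1-en-2-yl)-2,3-dihydro-1-benzofuran-5-yl]ethyl (2Z)-2-methylbut-2-enoate
Product: 23 (1R)-1-[(2S,3R)-3-(acetyloxy)-2-(3-hydroxyprop-1-en-2-yl)-2,3-dihydro-1-benzofuran-5-yl]ethyl (2Z)-2-methylbut-2-enoate
Conditions: HF·pyridine, pyridine, THF, 0 °C → rt
Reagents that add atoms: none
Why: Fluoride cleavage of a primary silyl ether under buffered, weakly acidic conditions that should leave both esters and both benzylic C–O bonds intact and avoid base-induced acyl migration.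

Step 16
Reactants: 23 (1R)-1-[(2S,3R)-3-(acetyloxy)-2-(3-hydroxyprop-1-en-2-yl)-2,3-dihydro-1-benzofuran-5-yl]ethyl (2Z)-2-methylbut-2-enoate
Product: 24 (1R)-1-[(2S,3R)-3-(acetyloxy)-2-(3-oxoprop-1-en-2-yl)-2,3-dihydro-1-benzofuran-5-yl]ethyl (2Z)-2-methylbut-2-enoate
Conditions: Dess–Martin periodinane, NaHCO3, CH2Cl2, 0 °C → rt
Reagents that add atoms: none
Why: Dess–Martin oxidation of a primary allylic alcohol; the buffered, non-nucleophilic conditions suit a 2-substituted acrolein whose allylic carbon bears an aryloxy leaving group.

## Compound list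

1 | 3-(trimethylsilyl)prop-2-yn-1-ol | `C[Si](C)(C)C#CCO` | starting material
2 | trimethyl[3-(methoxymethoxy)prop-1-yn-1-yl]silane | `COCOCC#C[Si](C)(C)C` | intermediate
3 | methacrolein | `C=C(C)C=O` | starting material
4 | bromo[3-(methoxymethoxy)-1-(trimethylsilyl)propa-1,2-dien-1-yl]zinc (racemic) | `COCOC=C=C([Zn]Br)[Si](C)(C)C` | intermediate (not isolated)
5 | rac-(3S,4R)-4-(methoxymethoxy)-2-methyl-6-(trimethylsilyl)hex-1-en-5-yn-3-ol (anti; one enantiomer drawn) | `C=C(C)[C@H](O)[C@H](OCOC)C#C[Si](C)(C)C` | intermediate
6 | (1R,2R)-2-(methoxymethoxy)-1-[(2S)-2-methyloxiran-2-yl]-4-(trimethylsilyl)but-3-yn-1-ol | `C[C@]1(CO1)[C@H](O)[C@H](OCOC)C#C[Si](C)(C)C` | intermediate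
7 | trichloroethylene | `ClC=C(Cl)Cl` | starting material
8 | trimethyl[(3R,4R)-4-{[(E)-1,2-dichloroethenyl]oxy}-3-(methoxymethoxy)-4-[(2S)-2-methyloxiran-2-yl]but-1-yn-1-yl]silane | `C[C@]1(CO1)[C@H](O/C(Cl)=C\Cl)[C@H](OCOC)C#C[Si](C)(C)C` | intermediate
9 | lithium 2-{[(1R,2R)-2-(methoxymethoxy)-1-[(2S)-2-methyloxiran-2-yl]-4-(trimethylsilyl)but-3-yn-1-yl]oxy}ethyn-1-ide | `C[C@]1(CO1)[C@H](OC#C[Li])[C@H](OCOC)C#C[Si](C)(C)C` | intermediate (not isolated)
10 | triethyl(2-{[(1R,2R)-2-(methoxymethoxy)-1-[(2S)-2-methyloxiran-2-yl]-4-(trimethylsilyl)but-3-yn-1-yl]oxy}ethynyl)silane | `C[C@]1(CO1)[C@H](OC#C[Si](CC)(CC)CC)[C@H](OCOC)C#C[Si](C)(C)C` | intermediate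
11 | triethyl(2-{[(1R,2R)-2-(methoxymethoxy)-1-[(2S)-2-methyloxiran-2-yl]but-3-yn-1-yl]oxy}ethynyl)silane | `C[C@]1(CO1)[C@H](OC#C[Si](CC)(CC)CC)[C@H](OCOC)C#C` | intermediate (key-step precursor)
12 | but-3-yn-2-one | `CC(=O)C#C` | starting material
13 | 2-ethynyl-2-methyl-1,3-dioxolane | `C#CC1(C)OCCO1` | intermediate
14 | triethyl{(2R,3R)-3-(methoxymethoxy)-5-(2-methyl-1,3-dioxolan-2-yl)-2-[(2S)-2-methyloxiran-2-yl]-2,3-dihydro-1-benzofuran-7-yl}silane | `C[C@]1(CO1)[C@@H]2Oc3c([Si](CC)(CC)CC)cc(C4(C)OCCO4)cc3[C@H]2OCOC` | intermediate (key-step product)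
15 | 2-[(2S,3R)-3-(methoxymethoxy)-5-(2-methyl-1,3-dioxolan-2-yl)-7-(triethylsilyl)-2,3-dihydro-1-benzofuran-2-yl]prop-2-en-1-ol | `C=C(CO)[C@@H]1Oc2c([Si](CC)(CC)CC)cc(C3(C)OCCO3)cc2[C@H]1OCOC` | intermediate
16 | 1-[(2S,3R)-3-hydroxy-2-(3-hydroxyprop-1-en-2-yl)-2,3-dihydro-1-benzofuran-5-yl]ethan-1-one | `C=C(CO)[C@@H]1Oc2ccc(C(C)=O)cc2[C@H]1O` | intermediate
17 | 1-[(2S,3R)-2-(3-{[tert-butyl(dimethyl)silyl]oxy}prop-1-en-2-yl)-3-hydroxy-2,3-dihydro-1-benzofuran-5-yl]ethan-1-one | `C=C(CO[Si](C)(C)C(C)(C)C)[C@@H]1Oc2ccc(C(C)=O)cc2[C@H]1O` | intermediate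
18 | (2S,3R)-5-acetyl-2-(3-{[tert-butyl(dimethyl)silyl]oxy}prop-1-en-2-yl)-2,3-dihydro-1-benzofuran-3-yl acetate | `C=C(CO[Si](C)(C)C(C)(C)C)[C@@H]1Oc2ccc(C(C)=O)cc2[C@H]1OC(C)=O` | intermediate
19 | (2S,3R)-2-(3-{[tert-butyl(dimethyl)silyl]oxy}prop-1-en-2-yl)-5-[(1R)-1-hydroxyethyl]-2,3-dihydro-1-benzofuran-3-yl acetate | `C=C(CO[Si](C)(C)C(C)(C)C)[C@@H]1Oc2ccc([C@@H](C)O)cc2[C@H]1OC(C)=O` | intermediate
20 | angelic acid, (2Z)-2-methylbut-2-enoic acid | `C/C=C(/C)C(=O)O` | starting material
21 | (2Z)-2-methylbut-2-enoic 2,4,6-trichlorobenzoic anhydride | `C/C=C(/C)C(=O)OC(=O)c1c(Cl)cc(Cl)cc1Cl` | intermediate (not isolated)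
22 | (1R)-1-[(2S,3R)-3-(acetyloxy)-2-(3-{[tert-butyl(dimethyl)silyl]oxy}prop-1-en-2-yl)-2,3-dihydro-1-benzofuran-5-yl]ethyl (2Z)-2-methylbut-2-enoate | `C=C(CO[Si](C)(C)C(C)(C)C)[C@@H]1Oc2ccc([C@@H](C)OC(=O)/C(C)=C\C)cc2[C@H]1OC(C)=O` | intermediate
23 | (1R)-1-[(2S,3R)-3-(acetyloxy)-2-(3-hydroxyprop-1-en-2-yl)-2,3-dihydro-1-benzofuran-5-yl]ethyl (2Z)-2-methylbut-2-enoate | `C=C(CO)[C@@H]1Oc2ccc([C@@H](C)OC(=O)/C(C)=C\C)cc2[C@H]1OC(C)=O` | intermediate
24 | (1R)-1-[(2S,3R)-3-(acetyloxy)-2-(3-oxoprop-1-en-2-yl)-2,3-dihydro-1-benzofuran-5-yl]ethyl (2Z)-2-methylbut-2-enoate | `C=C(C=O)[C@@H]1Oc2ccc([C@@H](C)OC(=O)/C(C)=C\C)cc2[C@H]1OC(C)=O` | target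

## Step count and least certain steps

Total steps: 16. Longest linear sequence: 15 (steps 1 to 6 and 8 to 16; step 7 is a one-step side branch).

**Step 8 (key step, proposed new method).**
- What may go wrong: the silyl-capped, electron-rich ynol ether alkyne may be too hindered to enter the oxidative cyclisation. Oligomerisation through the terminal alkyne of 11 or trimerisation of 13 would then take over. Regiocontrol may also be lost in part, and adventitious water may hydrate the ynol ether at the metal.
- Fallback (known chemistry; sets out from 3, comes back at 16): the cycloaddition is given up and the arene is bought. 3 is reduced (NaBH4, CeCl3, MeOH) to 2-methylprop-2-en-1-ol F1 and converted with PBr3 into 3-bromo-2-methylprop-1-ene F2. F2 alkylates a C2-symmetric chiral sulfide to give (2R,5R)-2,5-dimethyl-1-(2-methylprop-2-en-1-yl)thiolan-1-ium bromide F3. The sulfide enantiomer is chosen by the sense of induction found; the (2R,5R) form is written. With Cs2CO3 the ylide of F3 adds to 5-acetyl-2-hydroxybenzaldehyde F4, and the ortho phenoxide displaces the sulfide at the same carbon (sulfur-ylide annulation of a salicylaldehyde). This should give trans 1-[(2S,3R)-3-hydroxy-2-(prop-1-en-2-yl)-2,3-dihydro-1-benzofuran-5-yl]ethan-1-one F5. Allylic hydroxylation of the isopropenyl methyl group (SeO2 cat., t-BuOOH, CH2Cl2) then gives 16. The price is dependence on ylide selectivity and the return of an allylic C–H oxidation.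

**Step 10 (acid step).**
- What may go wrong: ionisation of the benzylic C3–O bond followed by loss of the C2 proton (aromatisation to the benzofuran) may compete with ipso-protonation at C7, which is slowed by the ketone that protects C3.
- Fallback (sets out from 14, comes back at 16): the silicon is removed before any strong acid is used and before the alkene exists. Ipso-iododesilylation of 14 with ICl (CH2Cl2, −78 °C) gives (2R,3R)-7-iodo-3-(methoxymethoxy)-5-(2-methyl-1,3-dioxolan-2-yl)-2-[(2S)-2-methyloxiran-2-yl]-2,3-dihydro-1-benzofuran F6. Hydrodeiodination (Pd(OAc)2, PPh3, HCO2Na, DMF; zerovalent palladium formed in situ) gives (2R,3R)-3-(methoxymethoxy)-5-(2-methyl-1,3-dioxolan-2-yl)-2-[(2S)-2-methyloxiran-2-yl]-2,3-dihydro-1-benzofuran F7. The isomerisation of step 9 then gives 2-[(2S,3R)-3-(methoxymethoxy)-5-(2-methyl-1,3-dioxolan-2-yl)-2,3-dihydro-1-benzofuran-2-yl]prop-2-en-1-ol F8. Only a mild acetal hydrolysis (dilute HCl, MeOH, 0 °C → rt) remains to reach 16.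

**Step 4 (O-dichlorovinylation).**
- What may go wrong: the potassium alkoxide sits next to an oxirane, so epoxide migration or opening may occur before dichloroacetylene traps the oxygen.
- Fallback (sets out from 6, comes back at 10): the two ynol ether carbons are built without a free alkoxide. Formylation of 6 (formic acetic anhydride, pyridine) gives (1R,2R)-2-(methoxymethoxy)-1-[(2S)-2-methyloxiran-2-yl]-4-(trimethylsilyl)but-3-yn-1-yl formate F9. Dichloro-olefination of the formate (PPh3, CCl4, THF, 60 °C) gives trimethyl[(3R,4R)-4-[(2,2-dichloroethenyl)oxy]-3-(methoxymethoxy)-4-[(2S)-2-methyloxiran-2-yl]but-1-yn-1-yl]silane F10. Treatment with n-BuLi and then Et3SiCl as in step 5 gives 10.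

**Step 14 (angeloylation).**
- What may go wrong: the activated angeloyl unit may isomerise from Z to E before the hindered secondary alcohol is acylated, and the p-alkoxybenzylic alcohol may ionise or eliminate on heating.
- Fallback (sets out from 18, comes back at 22): the ester bond is made from the other side. Reduction of 18 with the (R)-oxazaborolidine gives (2S,3R)-2-(3-{[tert-butyl(dimethyl)silyl]oxy}prop-1-en-2-yl)-5-[(1S)-1-hydroxyethyl]-2,3-dihydro-1-benzofuran-3-yl acetate F11. A Mitsunobu reaction with 20 (PPh3, diisopropyl azodicarboxylate, toluene, 0 °C) should give 22 with inversion, without ever activating the acid as an acyl electrophile.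

## Further compounds

F1 | step 8 | 2-methylprop-2-en-1-ol | `C=C(C)CO`
F2 | step 8 | 3-bromo-2-methylprop-1-ene | `C=C(C)CBr`
F3 | step 8 | (2R,5R)-2,5-dimethyl-1-(2-methylprop-2-en-1-yl)thiolan-1-ium bromide | `C=C(C)C[S+]1[C@H](C)CC[C@H]1C.[Br-]`
F4 | step 8 | 5-acetyl-2-hydroxybenzaldehyde | `CC(=O)c1ccc(O)c(C=O)c1`
F5 | step 8 | 1-[(2S,3R)-3-hydroxy-2-(prop-1-en-2-yl)-2,3-dihydro-1-benzofuran-5-yl]ethan-1-one | `C=C(C)[C@@H]1Oc2ccc(C(C)=O)cc2[C@H]1O`
F6 | step 10 | (2R,3R)-7-iodo-3-(methoxymethoxy)-5-(2-methyl-1,3-dioxolan-2-yl)-2-[(2S)-2-methyloxiran-2-yl]-2,3-dihydro-1-benzofuran | `C[C@]1(CO1)[C@@H]2Oc3c(I)cc(C4(C)OCCO4)cc3[C@H]2OCOC`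
F7 | step 10 | (2R,3R)-3-(methoxymethoxy)-5-(2-methyl-1,3-dioxolan-2-yl)-2-[(2S)-2-methyloxiran-2-yl]-2,3-dihydro-1-benzofuran | `C[C@]1(CO1)[C@@H]2Oc3ccc(C4(C)OCCO4)cc3[C@H]2OCOC`
F8 | step 10 | 2-[(2S,3R)-3-(methoxymethoxy)-5-(2-methyl-1,3-dioxolan-2-yl)-2,3-dihydro-1-benzofuran-2-yl]prop-2-en-1-ol | `C=C(CO)[C@@H]1Oc2ccc(C3(C)OCCO3)cc2[C@H]1OCOC`
F9 | step 4 | (1R,2R)-2-(methoxymethoxy)-1-[(2S)-2-methyloxiran-2-yl]-4-(trimethylsilyl)but-3-yn-1-yl formate | `C[C@]1(CO1)[C@H](OC=O)[C@H](OCOC)C#C[Si](C)(C)C`
F10 | step 4 | trimethyl[(3R,4R)-4-[(2,2-dichloroethenyl)oxy]-3-(methoxymethoxy)-4-[(2S)-2-methyloxiran-2-yl]but-1-yn-1-yl]silane | `C[C@]1(CO1)[C@H](OC=C(Cl)Cl)[C@H](OCOC)C#C[Si](C)(C)C`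
F11 | step 14 | (2S,3R)-2-(3-{[tert-butyl(dimethyl)silyl]oxy}prop-1-en-2-yl)-5-[(1S)-1-hydroxyethyl]-2,3-dihydro-1-benzofuran-3-yl acetate | `C=C(CO[Si](C)(C)C(C)(C)C)[C@@H]1Oc2ccc([C@H](C)O)cc2[C@H]1OC(C)=O`
A1 | alternative 1 | (2R,3R)-5-bromo-2-(2-hydroxypropan-2-yl)-2,3-dihydro-1-benzofuran-3-ol | `CC(C)(O)[C@@H]1Oc2ccc(Br)cc2[C@H]1O`
A2 | alternative 2 | 1-[(2S,3R)-2-(3-{[tert-butyl(dimethyl)silyl]oxy}prop-1-en-2-yl)-3-hydroxy-2,3-dihydro-1-benzofuran-5-yl]ethan-1-one | `C=C(CO[Si](C)(C)C(C)(C)C)[C@@H]1Oc2ccc(C(C)=O)cc2[C@H]1O`
A3 | alternative 3 | (2S,3R)-5-acetyl-2-(prop-1-en-2-yl)-2,3-dihydro-1-benzofuran-3-yl acetate | `C=C(C)[C@@H]1Oc2ccc(C(C)=O)cc2[C@H]1OC(C)=O`
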